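**Assumptions**
- Compound 1 is bought as the free acid (the parent acid of the fragrance ester methyl atratate); if only the methyl ester is in stock, one saponification precedes step 1.
- The sense of induction in step 4 cannot be predicted with certainty. The pseudo-enantiomer of the catalyst (quinidine- or quinine-derived) is chosen, from the result of the first run, so that the 3R product is formed.

**Retrosynthetic overview**
1. Target 10 ⇐ silyl-ethyl ester 9, by fluoride unmasking of the carboxylic acid.
2. 9 ⇐ aromatic ester 7 + (2E,6E)-farnesyl bromide 8, by enantioselective alkylative dearomatization at C5 of the arene; this forms the C–C bond and sets the only stereocentre.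
3. 7 ⇐ ester 3 by C5 formylation and hydrogenolysis (CHO → CH3); 3 ⇐ acid 1 + alcohol 2.
4. No ring is built: the only ring is the benzene ring of 1, carried through and dearomatized in step 4.

**Notes**
- Numbering: in arenes 1, 3 and 7 the ring is numbered from the carboxyl carbon (C1), with OH at C2 and C4. C5 of 7 becomes C3 of 9 and 10.
- Cat-A: the N-quinuclidinium 3,5-bis(trifluoromethyl)benzyl bromide of 9-amino-9-deoxy-epi-quinidine or 9-amino-9-deoxy-epi-quinine whose C9–NH carries an N′-[3,5-bis(trifluoromethyl)phenyl]urea (a bifunctional urea–quaternary ammonium phase-transfer catalyst).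

**Step 1**
Reactants: 1 2,4-dihydroxy-3,6-dimethylbenzoic acid; 2 2-(trimethylsilyl)ethanol
Product: 3 2-(trimethylsilyl)ethyl 2,4-dihydroxy-3,6-dimethylbenzoate
Conditions: PPh3 (1.1 equiv), DIAD (1.1 equiv), 2 (1.05 equiv), THF, 0 °C → rt
Reagents that add atoms: 2-(trimethylsilyl)ethanol (2), C[Si](C)(C)CCO
Why: Mitsunobu esterification: the carboxylic acid, far more acidic than the phenols, is alkylated at oxygen by the alkoxyphosphonium ion of the primary alcohol, so the hindered carboxyl carbon is never attacked and the phenols stay free.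

**Step 2**
Reactants: 3 2-(trimethylsilyl)ethyl 2,4-dihydroxy-3,6-dimethylbenzoate
Product: 5 2-(trimethylsilyl)ethyl 3-formyl-4,6-dihydroxy-2,5-dimethylbenzoate (CHO on the former C5–H carbon), via aryl iminium chloride 4 (not isolated)
Conditions: POCl3 (1.5 equiv), DMF (4 equiv), MeCN, 0 → 40 °C; then H2O, 50 °C, 30 min
Reagents that add atoms: N,N-dimethylformamide, CN(C)C=O; water, O
Why: Vilsmeier–Haack formylation: C5 is the only unsubstituted ring carbon and is ortho to C4–OH and para to C2–OH, and iminium salt 4 is hydrolysed to the aldehyde on aqueous work-up while the silyl-ethyl ester tolerates the fluoride-free, moderately acidic medium.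

**Step 3**
Reactants: 5 2-(trimethylsilyl)ethyl 3-formyl-4,6-dihydroxy-2,5-dimethylbenzoate
Product: 7 2-(trimethylsilyl)ethyl 2,4-dihydroxy-3,5,6-trimethylbenzoate, via 2-(trimethylsilyl)ethyl 4,6-dihydroxy-3-(hydroxymethyl)-2,5-dimethylbenzoate 6 (not isolated)
Conditions: H2 (1 atm), 10% Pd/C, AcOH/EtOAc 1:4, rt
Reagents that add atoms: none
Why: Benzylic hydrogenolysis of an ortho-hydroxy aryl aldehyde: Pd/C reduces CHO to benzylic alcohol 6, whose C–O bond (activated by the ortho-hydroxyl and acetic acid) is then cleaved to CH3, while arene, ester and C–Si bonds are inert.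

**Step 4**
Reactants: 7 2-(trimethylsilyl)ethyl 2,4-dihydroxy-3,5,6-trimethylbenzoate; 8 (2E,6E)-farnesyl bromide
Product: 9 2-(trimethylsilyl)ethyl (3R)-6-hydroxy-2,3,5-trimethyl-4-oxo-3-[(2E,6E)-3,7,11-trimethyldodeca-2,6,10-trien-1-yl]cyclohexa-1,5-diene-1-carboxylate
Conditions: 8 (1.05 equiv), Cat-A (10 mol%, pseudo-enantiomer giving the 3R product), Cs2CO3 (1.5 equiv, powdered), toluene, −20 °C, 48 h; then pH 4 citrate buffer
Reagents that add atoms: (2E,6E)-farnesyl bromide (8), CC(C)=CCC/C(C)=C/CC/C(C)=C/CBr
Why: Proposed new method: intermolecular enantioselective alkylative dearomatization of a resorcylate under bifunctional hydrogen-bond-donor phase-transfer catalysis; the carbonate ionizes the more acidic, non-chelated C4–OH (C2–OH stays locked in the ester hydrogen bond), the urea N–H pair of Cat-A clamps the phenoxide oxygen and so disfavours O-alkylation (as protic media do for phenoxides) while the ammonium/quinoline wall covers one π-face, and C5 (ortho to one oxygen and para to the other, the position resorcinols prefer over the carbon between the oxygens) attacks the bromide in an SN2 sense (E geometry kept; SN2′ would join two quaternary carbons) on its Re face (C4 > C6 > CH3) to give the 3R centre, the acidic product then resting as a poorly nucleophilic enolate; the closest known reaction types are the racemic lithium-base C5-farnesylation of dimethylorsellinate esters, the phase-transfer-catalysed intramolecular alkylative dearomatization of phenols and the phase-transfer allylation of β-keto ester enolates.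

**Step 5**
Reactants: 9 2-(trimethylsilyl)ethyl (3R)-6-hydroxy-2,3,5-trimethyl-4-oxo-3-[(2E,6E)-3,7,11-trimethyldodeca-2,6,10-trien-1-yl]cyclohexa-1,5-diene-1-carboxylate
Product: 10 (3R)-6-hydroxy-2,3,5-trimethyl-4-oxo-3-[(2E,6E)-3,7,11-trimethyldodeca-2,6,10-trien-1-yl]cyclohexa-1,5-diene-1-carboxylic acid
Conditions: TBAF (3 equiv), THF, 0 °C → rt; then cold 0.1 M HCl to pH 3, extraction at 0 °C
Reagents that add atoms: none
Why: Fluoride-induced β-silyl fragmentation of a 2-(trimethylsilyl)ethyl ester: fluoride attacks silicon and expels ethene and the carboxylate without acid, heat or attack at the hindered carbonyl, so the polyene, the dienone and the non-enolisable quaternary stereocentre are untouched.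

**Compound list**
1 | 2,4-dihydroxy-3,6-dimethylbenzoic acid | Cc1cc(O)c(C)c(O)c1C(=O)O | starting material
2 | 2-(trimethylsilyl)ethanol | C[Si](C)(C)CCO | starting material
3 | 2-(trimethylsilyl)ethyl 2,4-dihydroxy-3,6-dimethylbenzoate | Cc1cc(O)c(C)c(O)c1C(=O)OCC[Si](C)(C)C | intermediate
4 | N-({2,4-dihydroxy-3,6-dimethyl-5-[2-(trimethylsilyl)ethoxycarbonyl]phenyl}methylidene)-N-methylmethanaminium chloride (aryl iminium chloride) | Cc1c(C=[N+](C)C)c(O)c(C)c(O)c1C(=O)OCC[Si](C)(C)C.[Cl-] | intermediate (not isolated)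
5 | 2-(trimethylsilyl)ethyl 3-formyl-4,6-dihydroxy-2,5-dimethylbenzoate | Cc1c(C=O)c(O)c(C)c(O)c1C(=O)OCC[Si](C)(C)C | intermediate
6 | 2-(trimethylsilyl)ethyl 4,6-dihydroxy-3-(hydroxymethyl)-2,5-dimethylbenzoate | Cc1c(CO)c(O)c(C)c(O)c1C(=O)OCC[Si](C)(C)C | intermediate (not isolated)
7 | 2-(trimethylsilyl)ethyl 2,4-dihydroxy-3,5,6-trimethylbenzoate | Cc1c(C)c(O)c(C)c(O)c1C(=O)OCC[Si](C)(C)C | intermediate
8 | (2E,6E)-farnesyl bromide [(2E,6E)-1-bromo-3,7,11-trimethyldodeca-2,6,10-triene] | CC(C)=CCC/C(C)=C/CC/C(C)=C/CBr | starting material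
9 | 2-(trimethylsilyl)ethyl (3R)-6-hydroxy-2,3,5-trimethyl-4-oxo-3-[(2E,6E)-3,7,11-trimethyldodeca-2,6,10-trien-1-yl]cyclohexa-1,5-diene-1-carboxylate | CC(C)=CCC/C(C)=C/CC/C(C)=C/C[C@@]1(C)C(=O)C(C)=C(O)C(C(=O)OCC[Si](C)(C)C)=C1C | intermediate
10 | (3R)-6-hydroxy-2,3,5-trimethyl-4-oxo-3-[(2E,6E)-3,7,11-trimethyldodeca-2,6,10-trien-1-yl]cyclohexa-1,5-diene-1-carboxylic acid | CC(C)=CCC/C(C)=C/CC/C(C)=C/C[C@@]1(C)C(=O)C(C)=C(O)C(C(=O)O)=C1C | target

**Totals**
Total steps: 5. Longest linear sequence: 5 (1 → 3 → 5 → 7 → 9 → 10).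

**Three steps most likely to fail**

Step 4 (the proposed new step). The likely failures are O-farnesylation, attack at C3 (between the two oxygens) instead of C5, a second alkylation of the product enolate, product inhibition of the catalyst, or low enantiomeric excess. The fallback uses known chemistry and sets out from 7 and 8: deprotonation with LiHMDS (2.2 equiv) in toluene at −78 → 0 °C and alkylation of the lithium phenoxide at carbon gives racemic 2-(trimethylsilyl)ethyl 6-hydroxy-2,3,5-trimethyl-4-oxo-3-[(2E,6E)-farnesyl]cyclohexa-1,5-diene-1-carboxylate F1. Preparative chiral SFC on an amylose-type phase then separates the wanted (3R)-enantiomer, which is compound 9 and returns to the route there, from the (3S)-enantiomer F2, which is set aside. The same SFC method polishes 9 from step 4 if its ee is short of 98%.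

Step 5. The fragmentation may stall because 9 reacts as a delocalized anion, or basic fluoride may cause side reactions; the free β-hydroxy-enoic acid can also lose CO2 if warmed or over-acidified, so it is handled cold in any case. The fallback changes the carboxyl mask and sets out from 7: TBAF in THF at 40 °C cleaves the ester on the robust arene to give 2,4-dihydroxy-3,5,6-trimethylbenzoic acid F3. Acetone with TFAA/TFA (0 °C → rt) ties the carboxyl and C2–OH together as 7-hydroxy-2,2,5,6,8-pentamethyl-4H-1,3-benzodioxin-4-one F4. The step 4 conditions (Cat-A pseudo-enantiomer chosen for the 6R configuration) with 8 then give (6R)-2,2,5,6,8-pentamethyl-6-[(2E,6E)-3,7,11-trimethyldodeca-2,6,10-trien-1-yl]-4H-1,3-benzodioxine-4,7(6H)-dione F5. LiOH in THF/H2O at 0 °C opens this activated, neutral acylal with loss of acetone, and cold acidification to pH 3 returns to the route at 10.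

Step 2. The ester-deactivated ring may formylate sluggishly, or the HCl generated may erode the silyl-ethyl ester. The fallback replaces formylation/hydrogenolysis by aminomethylation/hydrogenolysis and sets out from 3: a phenolic Mannich reaction (morpholine, 37% aq. CH2O, EtOH, 60 °C) gives 2-(trimethylsilyl)ethyl 4,6-dihydroxy-2,5-dimethyl-3-(morpholin-4-ylmethyl)benzoate F6. Hydrogenolysis of the benzylic C–N bond (H2, Pd/C, AcOH, 60 °C) gives 7 directly, where it returns to the route, bypassing 5.

**Further compounds**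
F1 | step 4 | racemic 2-(trimethylsilyl)ethyl 6-hydroxy-2,3,5-trimethyl-4-oxo-3-[(2E,6E)-3,7,11-trimethyldodeca-2,6,10-trien-1-yl]cyclohexa-1,5-diene-1-carboxylate | CC(C)=CCC/C(C)=C/CC/C(C)=C/CC1(C)C(=O)C(C)=C(O)C(C(=O)OCC[Si](C)(C)C)=C1C
F2 | step 4 | 2-(trimethylsilyl)ethyl (3S)-6-hydroxy-2,3,5-trimethyl-4-oxo-3-[(2E,6E)-3,7,11-trimethyldodeca-2,6,10-trien-1-yl]cyclohexa-1,5-diene-1-carboxylate | CC(C)=CCC/C(C)=C/CC/C(C)=C/C[C@]1(C)C(=O)C(C)=C(O)C(C(=O)OCC[Si](C)(C)C)=C1C
F3 | step 5 | 2,4-dihydroxy-3,5,6-trimethylbenzoic acid | Cc1c(C)c(O)c(C)c(O)c1C(=O)O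
F4 | step 5 | 7-hydroxy-2,2,5,6,8-pentamethyl-4H-1,3-benzodioxin-4-one | Cc1c(C)c(O)c(C)c2OC(C)(C)OC(=O)c12
F5 | step 5 | (6R)-2,2,5,6,8-pentamethyl-6-[(2E,6E)-3,7,11-trimethyldodeca-2,6,10-trien-1-yl]-4H-1,3-benzodioxine-4,7(6H)-dione | CC(C)=CCC/C(C)=C/CC/C(C)=C/C[C@@]1(C)C(=O)C(C)=C2OC(C)(C)OC(=O)C2=C1C
F6 | step 2 | 2-(trimethylsilyl)ethyl 4,6-dihydroxy-2,5-dimethyl-3-(morpholin-4-ylmethyl)benzoate | Cc1c(CN2CCOCC2)c(O)c(C)c(O)c1C(=O)OCC[Si](C)(C)C
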